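**Plan**

- Retrosynthesis: the C2–C3 single bond of the propanoate is taken back to a C2=C3 alkene and cut there. The second cut is the O–acyl bond that ties the C19 chain to a malonate.
- Enabling feature: C3 is the benzylic carbon on the benzene ring para to the free OH, and C2 is alpha to the ester carbonyl C1. An aryl aldehyde carbon and a doubly activated malonate CH2 supply exactly this pair; the benzene ring is the only ring and is bought.
- Forward: Meldrum's acid 1 is opened by 1-nonadecanol 2 to half-ester 3, so the chain is joined first. 3 condenses with 4-hydroxybenzaldehyde 4, through iminium 5 and amine adduct 6, to coumarate 7 with loss of water and CO2. Hydrogenation of 7 gives target 8.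
- Stereochemistry: the target has no stereocentre. The E geometry of 7 arises in the decarboxylative elimination and is erased by the hydrogenation.
- No protecting group is used; the phenol stays free throughout.

Key step: step 2

Remark: the three inputs are taken as purchased, and the costly odd-chain alcohol 2 is the limiting reagent in step 1.

**Step 1**
Reactants: 1 Meldrum's acid (2,2-dimethyl-1,3-dioxane-4,6-dione) and 2 1-nonadecanol
Product: 3 nonadecyl hydrogen malonate
Conditions: 1 (1.1 equiv), toluene, reflux (110 °C)
Reagents that add atoms: none
Why: Ring-opening alcoholysis of Meldrum's acid, in which the primary alcohol adds to one of the two equivalent, strongly activated ring carbonyls and the acetonide fragment leaves as acetone; it should stop at the monoester because the carboxylic acid set free is no acylating agent.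

**Step 2**
Reactants: 3 nonadecyl hydrogen malonate and 4 4-hydroxybenzaldehyde
Product: 7 nonadecyl (E)-3-(4-hydroxyphenyl)prop-2-enoate, via benzylidene piperidinium ion 5 (not isolated), via beta-piperidino malonate half-ester 6 (not isolated)
Conditions: 4 (1.2 equiv), piperidine (0.1 equiv), pyridine, 70 °C; aq. HCl work-up
Reagents that add atoms: none
Why: Piperidine condenses with the aldehyde carbon of 4 to iminium ion 5, the malonate carbon of 3 (as its enol) adds to it in a Mannich-type step to give adduct 6, and 6 loses CO2 from its free acid arm and piperidine from the benzylic carbon in one anti-periplanar decarboxylative elimination that forms the C2=C3 double bond and returns the amine catalyst. The closest known reaction type is the Knoevenagel-Doebner condensation in its malonic half-ester form, which is well established for unprotected hydroxybenzaldehydes and monoalkyl malonates. No ring is closed and no stereocentre remains in the product; the E geometry should follow from the elimination conformer that keeps the aryl group and the ester apart, and it is removed in step 3 in any case. The step needs loss of exactly one acyl arm, and the substrate secures this because only the carboxylic acid of 3 can leave as CO2 while the nonadecyl ester cannot, so the product is an ester that can neither decarboxylate a second time to a vinylphenol nor lose its chain. The phenol must stay a spectator, which the weakly basic amine medium and the absence of any acylating or alkylating agent ensure, and iminium activation offsets the lower electrophilicity of the electron-rich aldehyde.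

**Step 3**
Reactants: 7 nonadecyl (E)-3-(4-hydroxyphenyl)prop-2-enoate
Product: 8 nonadecyl 3-(4-hydroxyphenyl)propanoate
Conditions: H2 (1 atm), Pd/C (10 wt% Pd), EtOAc/THF, rt
Reagents that add atoms: none
Why: Heterogeneous catalytic hydrogenation of a conjugated, disubstituted C=C over Pd/C is fast at room temperature and 1 atm, conditions under which the alkyl ester, the free phenol and the benzene ring are not reduced, and no stereocentre is created.

**Compound list**

1 | Meldrum's acid (2,2-dimethyl-1,3-dioxane-4,6-dione) | CC1(C)OC(=O)CC(=O)O1 | starting material
2 | 1-nonadecanol | CCCCCCCCCCCCCCCCCCCO | starting material
3 | nonadecyl hydrogen malonate (3-(nonadecyloxy)-3-oxopropanoic acid) | CCCCCCCCCCCCCCCCCCCOC(=O)CC(=O)O | intermediate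
4 | 4-hydroxybenzaldehyde | O=Cc1ccc(O)cc1 | starting material
5 | 1-[(4-hydroxyphenyl)methylidene]piperidin-1-ium (benzylidene piperidinium ion; forms in the flask, not isolated) | Oc1ccc(C=[N+]2CCCCC2)cc1 | intermediate
6 | 3-(4-hydroxyphenyl)-2-(nonadecyloxycarbonyl)-3-(piperidin-1-yl)propanoic acid (beta-piperidino malonate half-ester; not isolated; two uncontrolled stereocentres, formed as a mixture) | CCCCCCCCCCCCCCCCCCCOC(=O)C(C(=O)O)C(N1CCCCC1)c1ccc(O)cc1 | intermediate
7 | nonadecyl (E)-3-(4-hydroxyphenyl)prop-2-enoate | CCCCCCCCCCCCCCCCCCCOC(=O)/C=C/c1ccc(O)cc1 | intermediate
8 | nonadecyl 3-(4-hydroxyphenyl)propanoate | CCCCCCCCCCCCCCCCCCCOC(=O)CCc1ccc(O)cc1 | target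

**Totals**

Total step count: 3
Longest linear sequence: 3 steps (2 → 3 → 7 → 8)

**Steps most likely to fail**

1. Step 2 (key step). The phenoxide-deactivated aldehyde may condense slowly, so that thermal self-decarboxylation of the half-ester uses up the chain-bearing partner before the C–C bond forms. The fallback sets out from 4 and returns at 7. The same C2=C3 bond is made with cheap malonic acid in excess under classical Doebner conditions (piperidine cat., pyridine, 80–90 °C), which should give (E)-3-(4-hydroxyphenyl)prop-2-enoic acid F1. The chain is then attached by Fischer esterification of the acid with alcohol 2 (p-TsOH cat., toluene, Dean-Stark reflux), under which the phenol is not acylated, to deliver 7.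

2. Step 1. Incomplete ring opening by the waxy alcohol, or partial thermal decarboxylation of the product at reflux, would leave neutral C19 impurities that are hard to remove from the soap-like half-ester. The fallback sets out from 2 and returns at 3. Steglich coupling of 2 with purchased mono-tert-butyl malonate (DCC, DMAP cat., CH2Cl2, 0 °C to rt) should give tert-butyl nonadecyl malonate F2, a neutral diester that can be purified by chromatography. Acidolysis of the tert-butyl ester (TFA, CH2Cl2, rt) then releases 3 without touching the primary alkyl ester.

3. Step 3. Traces of pyridine or piperidine carried over from step 2 may poison the catalyst, or the waxy ester may deposit on it, so that hydrogen uptake stalls. The fallback sets out from 7 and returns at 8. A metal-free diimide reduction (p-toluenesulfonyl hydrazide in portions, NaOAc, DME/H2O, reflux) transfers two hydrogens to the C=C by concerted syn addition and is indifferent to amine traces; the ester, the phenol and the arene are inert to diimide. No new compound arises on this path (F0).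

**Further compounds**

F1 | step 2 | (E)-3-(4-hydroxyphenyl)prop-2-enoic acid (p-coumaric acid) | O=C(O)/C=C/c1ccc(O)cc1
F2 | step 1 | tert-butyl nonadecyl malonate | CCCCCCCCCCCCCCCCCCCOC(=O)CC(=O)OC(C)(C)C
F0 | step 3 | none | none
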